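**Retrosynthetic overview**
1. Ring E (seven-membered) is closed last by Dieckmann-type C-acylation of the only free CH of the ring-A cyclopentadiene by the ester on the piperidine; ring A is built onto the cycloheptenone (ring B) by Tsuji–Trost allylation of a β-keto ester, enol triflation and palladium-catalysed ketone α-alkenylation.
2. Rings C and D (the indolizidine) arise together from a side arm of a ring-B azido dienone: Nazarov cyclization to a five-membered oxyallyl cation, azide capture (ring C), Schmidt-type expansion of that five-membered carbocycle to the six-membered lactam (ring D), reductive termination.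
3. Enabling feature: the piperidine (N, CH2, CH(CH3), CH, CH2, CH) shares its N–CH bond with the pyrrolidine, and N reaches that ring-fusion CH through a three-carbon chain (CH2–CH–quaternary C). Ring D is therefore a 2-methylcyclopentanone-type carbocycle (C=O, CHCH3, CH, CH2, CH) with the nitrogen of an azide on that chain inserted between the carbonyl carbon (the later N–CH2) and the ring-fusion carbon.
4. Ring B comes from cyclohepta-2,6-dienone: enantioselective conjugate addition sets the CH(CH2N) centre, two enolate alkylations set the quaternary methyl carbon, hydroxymethylation and oxidative transposition give the enone that carries the ring-A attachment carbon.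
5. Order of ring formation: B, then C + D (through a five-membered carbocycle), then A, then E.

Key step: step 16

Assumption: the ring-A cyclopentadiene 33 and the hydroxyfulvenes 34–37 are written as single tautomers although they interconvert by proton shifts; 25–27 are mixtures of epimers at the two piperidinone carbons until step 18.

**Route**

Step 1
Reactants: 1 cycloheptanone
Product: 2 cyclohepta-2,6-dien-1-one
Conditions: 2-iodoxybenzoic acid (2.5 equiv), DMSO/fluorobenzene, 75 °C
Reagents that add atoms: none
Why: 2-iodoxybenzoic acid dehydrogenates ketones α,β to the carbonyl through the enol, and an excess should desaturate both sides of the symmetric ketone; no stereocentre is formed.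

Step 2
Reactants: 2 cyclohepta-2,6-dien-1-one
Product: 4 (S)-6-(hydroxymethyl)cyclohept-2-en-1-one, via silyl ketone 3 (not isolated)
Conditions: (i-PrO)Me2SiCH2MgCl, CuBr·SMe2 (5 mol %), (R)-1-[(S)-2-(diphenylphosphino)ferrocenyl]ethyldicyclohexylphosphine or its enantiomer (6 mol %), t-BuOMe, −78 °C; then KF, KHCO3, 30% H2O2, THF/MeOH, rt
Reagents that add atoms: [(isopropoxydimethylsilyl)methyl]magnesium chloride, CC(C)O[Si](C)(C)C[Mg]Cl; hydrogen peroxide, OO
Why: copper-catalysed enantioselective conjugate addition of a Grignard reagent to a cyclic enone should set the C6 stereocentre under control of the chiral diphosphine (enantiomer chosen to give S), and Tamao–Fleming oxidation then turns C–Si into C–OH without touching it.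

Step 3
Reactants: 4 (S)-6-(hydroxymethyl)cyclohept-2-en-1-one
Product: 5 (S)-6-{[(tert-butyldimethylsilyl)oxy]methyl}cyclohept-2-en-1-one
Conditions: TBSCl, imidazole, DMF, 0 °C to rt
Reagents that add atoms: tert-butyldimethylsilyl chloride, CC(C)(C)[Si](C)(C)Cl
Why: silylation of the primary alcohol traps the open hydroxy ketone and protects it for the enolate steps.

Step 4
Reactants: 5 (S)-6-{[(tert-butyldimethylsilyl)oxy]methyl}cyclohept-2-en-1-one
Product: 6 (6S,7R)-7-allyl-6-{[(tert-butyldimethylsilyl)oxy]methyl}cyclohept-2-en-1-one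
Conditions: LDA, THF, −78 °C; allyl bromide, DMPU, −78 to −20 °C
Reagents that add atoms: allyl bromide, C=CCBr
Why: kinetic deprotonation can only take place at C7 (the other α-carbon is vinylic) and the cross-conjugated enolate should be allylated anti to the C6 substituent; the C7 configuration is re-formed in step 5 and is of no consequence.

Step 5
Reactants: 6 (6S,7R)-7-allyl-6-{[(tert-butyldimethylsilyl)oxy]methyl}cyclohept-2-en-1-one
Product: 7 (6S,7S)-7-allyl-6-{[(tert-butyldimethylsilyl)oxy]methyl}-7-methylcyclohept-2-en-1-one
Conditions: LDA, THF, −78 °C; MeI, DMPU, −78 to 0 °C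
Reagents that add atoms: iodomethane, CI
Why: the C7 enolate should be methylated on the face opposite the neighbouring CH2OSi group (1,2-induction in enolate alkylation), which sets the quaternary centre with methyl trans and allyl cis to that group, as the pyrrolidine later requires.

Step 6
Reactants: 7 (6S,7S)-7-allyl-6-{[(tert-butyldimethylsilyl)oxy]methyl}-7-methylcyclohept-2-en-1-one
Product: 9 (6S,7S)-7-allyl-6-{[(tert-butyldimethylsilyl)oxy]methyl}-1-(hydroxymethyl)-7-methylcyclohept-2-en-1-ol (C1 epimers), via silyl carbinol 8 (not isolated)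
Conditions: (i-PrO)Me2SiCH2MgCl, CeCl3, THF, −78 to 0 °C; then KF, KHCO3, 30% H2O2, THF/MeOH, rt
Reagents that add atoms: [(isopropoxydimethylsilyl)methyl]magnesium chloride, CC(C)O[Si](C)(C)C[Mg]Cl; hydrogen peroxide, OO
Why: 1,2-addition of the silylmethyl organocerium reagent to the hindered, non-enolisable enone carbonyl followed by Tamao–Fleming oxidation is a nucleophilic hydroxymethylation; the new carbinol centre is destroyed in step 8.

Step 7
Reactants: 9 the diol from step 6
Product: 10 [(6S,7S)-7-allyl-6-{[(tert-butyldimethylsilyl)oxy]methyl}-1-hydroxy-7-methylcyclohept-2-en-1-yl]methyl pivalate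
Conditions: PivCl, pyridine, DMAP (cat.), CH2Cl2, 0 °C
Reagents that add atoms: pivaloyl chloride, CC(C)(C)C(Cl)=O
Why: only the primary hydroxyl is acylated, the tertiary allylic one being too hindered; the pivalate is the later leaving group for the allylation in step 20.

Step 8
Reactants: 10 the hydroxy pivalate
Product: 11 [(6S,7S)-7-allyl-6-{[(tert-butyldimethylsilyl)oxy]methyl}-7-methyl-3-oxocyclohept-1-en-1-yl]methyl pivalate
Conditions: pyridinium chlorochromate [C5H5NH][CrO3Cl], 4 Å molecular sieves, CH2Cl2, rt
Reagents that add atoms: none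
Why: oxidative 1,3-transposition of a tertiary allylic alcohol (chromate ester, [3,3]-shift, oxidation; Dauben–Michno reaction) should move the oxygen to the far end of the allyl unit and give the β-substituted cycloheptenone without touching a stereocentre.

Step 9
Reactants: 11 the silyl ether enone
Product: 12 [(6S,7S)-7-allyl-6-(hydroxymethyl)-7-methyl-3-oxocyclohept-1-en-1-yl]methyl pivalate
Conditions: HF·pyridine, THF/pyridine, 0 °C to rt
Reagents that add atoms: none
Why: fluoride cleaves the primary silyl ether while the pivalate and the enone are stable to buffered HF.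

Step 10
Reactants: 12 the primary alcohol
Product: 13 [(6S,7S)-7-allyl-6-(azidomethyl)-7-methyl-3-oxocyclohept-1-en-1-yl]methyl pivalate
Conditions: PPh3, DIAD, (PhO)2P(O)N3, THF, 0 °C to rt
Reagents that add atoms: diphenylphosphoryl azide, [N-]=[N+]=NP(=O)(Oc1ccccc1)Oc1ccccc1
Why: Mitsunobu displacement at the primary carbon installs the azide at room temperature, below the temperature at which the azide would add to the allyl group.

Step 11
Reactants: 13 the allyl azide
Product: 14 [(6S,7S)-6-(azidomethyl)-7-methyl-3-oxo-7-(2-oxoethyl)cyclohept-1-en-1-yl]methyl pivalate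
Conditions: O3 (1 equiv, dosed), CH2Cl2/MeOH, pyridine, −78 °C; then Me2S
Reagents that add atoms: ozone, [O-][O+]=O
Why: ozonolysis should cleave the electron-rich terminal alkene much faster than the conjugated, electron-poor ring alkene, and alkyl azides tolerate ozone when the work-up uses a sulfide and no phosphine.

Step 12
Reactants: 14 the aldehyde
Product: 15 [(6S,7S)-6-(azidomethyl)-7-methyl-3-oxo-7-(3-oxoprop-1-en-2-yl)cyclohept-1-en-1-yl]methyl pivalate
Conditions: dimethylmethylideneammonium iodide, Et3N, CH2Cl2, rt
Reagents that add atoms: N,N-dimethylmethaniminium iodide, C=[N+](C)C.[I-]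
Why: Mannich reaction of the aldehyde enol and amine-promoted loss of dimethylamine (α-methylenation of an aldehyde) gives the 2-substituted acrolein; it is used at once because the azide can add to the activated alkene on standing.

Step 13
Reactants: 16 but-2-yn-1-ol
Product: 17 (but-2-yn-1-yloxy)(tert-butyl)dimethylsilane
Conditions: TBSCl, imidazole, CH2Cl2, rt
Reagents that add atoms: tert-butyldimethylsilyl chloride, CC(C)(C)[Si](C)(C)Cl
Why: routine silylation of a primary alcohol.

Step 14
Reactants: 15 the enal; 17 (but-2-yn-1-yloxy)(tert-butyl)dimethylsilane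
Product: 20 divinyl carbinol (carbinol epimers) of the azido cycloheptenone, via alkenylzirconocene chloride 18 (not isolated), via alkenyl(methyl)zinc 19 (not isolated)
Conditions: (C5H5)2Zr(H)Cl, THF, 40 °C; Me2Zn, toluene, −65 °C; then 15, −30 to 0 °C
Reagents that add atoms: none
Why: syn-hydrozirconation of the internal alkyne places zirconium on the methyl-bearing carbon after equilibration (E geometry), and zirconium-to-zinc transmetalation gives an alkenylzinc that should add 1,2 to the aldehyde only, leaving the ring enone, azide and ester; the carbinol centre is removed in step 15.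

Step 15
Reactants: 20 the divinyl carbinol
Product: 21 [(6S,7S)-6-(azidomethyl)-7-[(4E)-6-{[tert-butyl(dimethyl)silyl]oxy}-4-methyl-3-oxohexa-1,4-dien-2-yl]-7-methyl-3-oxocyclohept-1-en-1-yl]methyl pivalate
Conditions: 1,1,1-triacetoxy-1,1-dihydro-1,2-benziodoxol-3(1H)-one (DMP), NaHCO3, CH2Cl2, 0 °C
Reagents that add atoms: none
Why: mild oxidation of the bis-allylic alcohol gives the cross-conjugated dienone without isomerising the E alkene.

Step 16
Reactants: 21 the azido dienone
Product: 25 tricyclic lactam (indolizidin-5-one fused to ring B; epimers at the methyl- and silyloxymethyl-bearing carbons), via oxyallyl cation 22 (not isolated), via aminodiazonium enolate 23 (not isolated), via acyliminium enolate 24 (not isolated)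
Conditions: BF3·OEt2 (3 equiv), degassed CH2Cl2 under argon, −78 to −20 °C; then Et3SiH, CF3CO2H, −20 to 0 °C
Reagents that add atoms: none
Why: BF3 triggers a conrotatory 4π-electrocyclization (Nazarov cyclization) that joins the methylene carbon to the alkene carbon bearing CH2OSi and gives the five-membered 2-oxidocyclopentenyl cation 22; the azide captures the cation terminus next to the quaternary carbon (5-exo closure of the pyrrolidine, ring C) to give 23, and a Schmidt-type 1,2-shift of the acyl carbon from carbon to nitrogen with loss of N2 expands the five-membered carbocycle by one atom to the six-membered lactam (ring D) as the acyliminium/enolate 1,4-dipole 24, which CF3CO2H protonates on carbon and Et3SiH reduces at the iminium carbon. The closest known reaction type is the domino Nazarov cyclization/azide capture/Schmidt rearrangement of 1,4-dien-3-ones carrying a 3-azidopropyl group on an α-carbon, which gives indolizidinones, here ended by ionic hydrogenation of the N-acyliminium ion instead of oxygen trapping. The carbocycle closes by electrocyclization, ring C by 5-exo attack of nitrogen on the allyl cation, and ring D forms by ring expansion, not by a separate cyclization. The ring-fusion C–H should be set by hydride delivery to the convex face of the cis-fused cycloheptane–pyrrolidine unit, syn to the angular methyl group, whereas the two piperidinone carbons (from torquoselectivity and kinetic C-protonation) are not controlled here and are corrected in step 18. The step needs the azide to trap the oxyallyl cation faster than it attacks the ring-B enone, which the low temperature, the high cyclization rate of the α,α'-disubstituted dienone and the intramolecular five-ring capture should secure (the ring-B carbonyl is a deactivated β,β-disubstituted enone), and it needs exclusion of O2, which would trap 24 as an endoperoxide.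

Step 17
Reactants: 25 the tricyclic lactam
Product: 27 tricyclic lactam methyl ester (epimer mixture), via carboxylic acid 26 (not isolated)
Conditions: CrO3, H2SO4, H2O/acetone, 0 °C; then Me3SiCHN2, MeOH/toluene, 0 °C
Reagents that add atoms: water, O; trimethylsilyldiazomethane, C[Si](C)(C)C=[N+]=[N-]
Why: chromic acid cleaves the primary silyl ether (or oxidises any alcohol already freed in step 16) and takes it through the aldehyde hydrate to the acid, which the diazoalkane methylates.

Step 18
Reactants: 27 the lactam ester mixture
Product: 28 lactam ester as the single all-equatorial diastereomer (ester cis to the ring-fusion C–C bond and trans to the methyl group)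
Conditions: KOt-Bu (0.3 equiv), t-BuOH/THF, 25 °C; AcOH quench
Reagents that add atoms: none
Why: reversible enolisation α to the ester and α to the lactam carbonyl should funnel all four epimers into the thermodynamic 3,4-trans-4,6-cis piperidinone, which has exactly the relative configuration of the target.

Step 19
Reactants: 29 3-[(tert-butyldimethylsilyl)oxy]propanal
Product: 30 methyl 5-[(tert-butyldimethylsilyl)oxy]-3-oxopentanoate
Conditions: N2CHCO2Me, SnCl2 (10 mol %), CH2Cl2, rt
Reagents that add atoms: methyl diazoacetate, COC(=O)C=[N+]=[N-]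
Why: Roskamp homologation (addition of the diazo ester to the aldehyde, 1,2-hydride shift, loss of N2) gives the β-keto ester directly.

Step 20
Reactants: 28 the lactam ester; 30 methyl 5-[(tert-butyldimethylsilyl)oxy]-3-oxopentanoate
Product: 31 C-allylated β-keto ester (epimers at the new CH)
Conditions: 30 (2 equiv), NaH, THF, 0 °C; then 28, Pd(PPh3)4 (5 mol %), 50 °C
Reagents that add atoms: none
Why: Tsuji–Trost allylation, in which zerovalent palladium ionises the allylic pivalate and the soft β-keto ester enolate attacks the unsubstituted CH2 terminus of the π-allyl complex, which restores the conjugated enone.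

Step 21
Reactants: 31 the allylated β-keto ester
Product: 32 enol triflate with the triflate cis to the ring-bearing CH2 group
Conditions: KHMDS, 18-crown-6, THF, −78 °C; PhNTf2, −78 to 0 °C
Reagents that add atoms: N-phenylbis(trifluoromethanesulfonimide), O=S(=O)(N(c1ccccc1)S(=O)(=O)C(F)(F)F)C(F)(F)F
Why: the β-keto ester is by far the most acidic site, and O-sulfonylation of its non-chelated potassium enolate should give the enol triflate with the oxygen trans to the ester, the geometry needed for ring closure; PhNTf2 is used because triflic anhydride would activate the lactam.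

Step 22
Reactants: 32 the enol triflate
Product: 33 ring-A cyclopentadiene (rings A to D; cyclopentadiene bearing the methyl ester and the silyloxyethyl chain and fused to the cycloheptenone)
Conditions: Pd2(dba)3 (5 mol %), Xantphos (12 mol %), K3PO4, toluene, 80 °C; AcOH quench
Reagents that add atoms: none
Why: intramolecular palladium-catalysed α-alkenylation of a ketone, in which zerovalent palladium inserts into the C–OTf bond, the enone is deprotonated at its γ-CH2 to the dienolate and C–C reductive elimination at the α-carbon closes the five-membered ring, after which proton shifts give the conjugated cyclopentadiene.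

Step 23
Reactants: 33 the ring-A cyclopentadiene
Product: 34 pentacyclic hydroxyfulvene lactam (silyl ether)
Conditions: DBU (1.5 equiv), toluene, 90 °C; then aqueous KHSO4
Reagents that add atoms: none
Why: Dieckmann-type condensation in which the cyclopentadienide (the only ring C–H lies next to the ester-bearing carbon) attacks the piperidine methyl ester, possible only for the cis isomer set in step 18, to close the seven-membered ring E as the hydrogen-bonded hydroxyfulvene; DBU is too weak to epimerise the lactam α-carbon.

Step 24
Reactants: 34 the hydroxyfulvene lactam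
Product: 36 O-silyl derivative of the target, via silyl hemiaminal 35 (not isolated)
Conditions: IrCl(CO)(PPh3)2 (2 mol %), (Me2HSi)2O, toluene, 25 °C; then Et3SiH, CF3CO2H, CH2Cl2, 0 °C
Reagents that add atoms: none
Why: iridium-catalysed hydrosilylation should reduce the tertiary lactam selectively over the ester and the vinylogous-acid ketone (the acidic fulvenol is silylated in the flask and freed on work-up), and ionic hydrogenation of the resulting N,O-acetal gives the amine without passing through an enamine, so the adjacent methyl-bearing centre should be kept.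

Step 25
Reactants: 36 O-silyl derivative of the target
Product: 37 target
Conditions: HF·pyridine, THF/pyridine, 0 °C to rt
Reagents that add atoms: none
Why: fluoride removes the primary silyl ether and leaves the methyl ester, the hydroxyfulvene and the amine untouched.

**Compound list**
1 | cycloheptanone | O=C1CCCCCC1 | starting material
2 | cyclohepta-2,6-dien-1-one | O=C1C=CCCC=C1 | intermediate
3 | (S)-6-{[dimethyl(propan-2-yloxy)silyl]methyl}cyclohept-2-en-1-one | CC(C)O[Si](C)(C)C[C@H]1CCC=CC(=O)C1 | intermediate
4 | (S)-6-(hydroxymethyl)cyclohept-2-en-1-one | OC[C@H]1CCC=CC(=O)C1 | intermediate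
5 | (S)-6-{[(tert-butyldimethylsilyl)oxy]methyl}cyclohept-2-en-1-one | CC(C)(C)[Si](C)(C)OC[C@H]1CCC=CC(=O)C1 | intermediate
6 | (6S,7R)-7-allyl-6-{[(tert-butyldimethylsilyl)oxy]methyl}cyclohept-2-en-1-one | CC(C)(C)[Si](C)(C)OC[C@H]1CCC=CC(=O)[C@@H]1CC=C | intermediate
7 | (6S,7S)-7-allyl-6-{[(tert-butyldimethylsilyl)oxy]methyl}-7-methylcyclohept-2-en-1-one | CC(C)(C)[Si](C)(C)OC[C@H]1CCC=CC(=O)[C@@]1(C)CC=C | intermediate
8 | silyl carbinol: 7 after 1,2-addition of the (isopropoxydimethylsilyl)methyl group (C1 epimers) | CC(C)(C)[Si](C)(C)OC[C@H]1CCC=CC(O)(C[Si](C)(C)OC(C)C)[C@@]1(C)CC=C | intermediate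
9 | (6S,7S)-7-allyl-6-{[(tert-butyldimethylsilyl)oxy]methyl}-1-(hydroxymethyl)-7-methylcyclohept-2-en-1-ol (C1 epimers) | CC(C)(C)[Si](C)(C)OC[C@H]1CCC=CC(O)(CO)[C@@]1(C)CC=C | intermediate
10 | [(6S,7S)-7-allyl-6-{[(tert-butyldimethylsilyl)oxy]methyl}-1-hydroxy-7-methylcyclohept-2-en-1-yl]methyl pivalate | CC(C)(C)[Si](C)(C)OC[C@H]1CCC=CC(O)(COC(=O)C(C)(C)C)[C@@]1(C)CC=C | intermediate
11 | [(6S,7S)-7-allyl-6-{[(tert-butyldimethylsilyl)oxy]methyl}-7-methyl-3-oxocyclohept-1-en-1-yl]methyl pivalate | CC(C)(C)[Si](C)(C)OC[C@H]1CCC(=O)C=C(COC(=O)C(C)(C)C)[C@@]1(C)CC=C | intermediate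
12 | [(6S,7S)-7-allyl-6-(hydroxymethyl)-7-methyl-3-oxocyclohept-1-en-1-yl]methyl pivalate | OC[C@H]1CCC(=O)C=C(COC(=O)C(C)(C)C)[C@@]1(C)CC=C | intermediate
13 | [(6S,7S)-7-allyl-6-(azidomethyl)-7-methyl-3-oxocyclohept-1-en-1-yl]methyl pivalate | [N-]=[N+]=NC[C@H]1CCC(=O)C=C(COC(=O)C(C)(C)C)[C@@]1(C)CC=C | intermediate
14 | [(6S,7S)-6-(azidomethyl)-7-methyl-3-oxo-7-(2-oxoethyl)cyclohept-1-en-1-yl]methyl pivalate | [N-]=[N+]=NC[C@H]1CCC(=O)C=C(COC(=O)C(C)(C)C)[C@@]1(C)CC=O | intermediate
15 | [(6S,7S)-6-(azidomethyl)-7-methyl-3-oxo-7-(3-oxoprop-1-en-2-yl)cyclohept-1-en-1-yl]methyl pivalate | [N-]=[N+]=NC[C@H]1CCC(=O)C=C(COC(=O)C(C)(C)C)[C@@]1(C)C(=C)C=O | intermediate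
16 | but-2-yn-1-ol | CC#CCO | starting material
17 | (but-2-yn-1-yloxy)(tert-butyl)dimethylsilane | CC#CCO[Si](C)(C)C(C)(C)C | intermediate
18 | (E)-alkenylzirconocene chloride from 17 (zirconium on the methyl-bearing carbon) | C/C(=C\CO[Si](C)(C)C(C)(C)C)[Zr](Cl)(C1C=CC=C1)C1C=CC=C1 | intermediate
19 | (E)-alkenyl(methyl)zinc from 18 | C/C(=C\CO[Si](C)(C)C(C)(C)C)[Zn]C | intermediate
20 | divinyl carbinol: 15 after 1,2-addition of the alkenyl group (carbinol epimers) | [N-]=[N+]=NC[C@H]1CCC(=O)C=C(COC(=O)C(C)(C)C)[C@@]1(C)C(=C)C(O)/C(C)=C/CO[Si](C)(C)C(C)(C)C | intermediate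
21 | azido dienone: [(6S,7S)-6-(azidomethyl)-7-[(4E)-6-{[tert-butyl(dimethyl)silyl]oxy}-4-methyl-3-oxohexa-1,4-dien-2-yl]-7-methyl-3-oxocyclohept-1-en-1-yl]methyl pivalate | [N-]=[N+]=NC[C@H]1CCC(=O)C=C(COC(=O)C(C)(C)C)[C@@]1(C)C(=C)C(=O)/C(C)=C/CO[Si](C)(C)C(C)(C)C | intermediate
22 | 2-oxidocyclopentenyl (oxyallyl) cation from the Nazarov closure, drawn without boron | [N-]=[N+]=NC[C@H]1CCC(=O)C=C(COC(=O)C(C)(C)C)[C@@]1(C)[C+]1CC(CO[Si](C)(C)C(C)(C)C)C(C)=C1[O-] | intermediate
23 | spiro aminodiazonium enolate after azide capture | N#[N+]N1C[C@H]2CCC(=O)C=C(COC(=O)C(C)(C)C)[C@@]2(C)C13CC(CO[Si](C)(C)C(C)(C)C)C(C)=C3[O-] | intermediate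
24 | N-acyliminium enolate (1,4-dipole) after ring expansion | [O-]C1=C(C)C(CO[Si](C)(C)C(C)(C)C)CC2=[N+]1C[C@H]1CCC(=O)C=C(COC(=O)C(C)(C)C)[C@@]21C | intermediate
25 | tricyclic lactam: 6-methyl-7-{[(tert-butyldimethylsilyl)oxy]methyl}indolizidin-5-one whose C1 (quaternary, methyl) to C2 bond is shared with the pivaloyloxymethyl cycloheptenone; epimers at C6 and C7 | CC1C(CO[Si](C)(C)C(C)(C)C)C[C@H]2N(C[C@H]3CCC(=O)C=C(COC(=O)C(C)(C)C)[C@@]23C)C1=O | intermediate
26 | the corresponding carboxylic acid (CO2H in place of CH2OSi; epimers) | CC1C(C(=O)O)C[C@H]2N(C[C@H]3CCC(=O)C=C(COC(=O)C(C)(C)C)[C@@]23C)C1=O | intermediate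
27 | the corresponding methyl ester (epimers) | CC1C(C(=O)OC)C[C@H]2N(C[C@H]3CCC(=O)C=C(COC(=O)C(C)(C)C)[C@@]23C)C1=O | intermediate
28 | lactam methyl ester, single diastereomer (ester trans to methyl, cis to the ring-fusion C–C bond) | C[C@H]1[C@H](C(=O)OC)C[C@H]2N(C[C@H]3CCC(=O)C=C(COC(=O)C(C)(C)C)[C@@]23C)C1=O | intermediate
29 | 3-[(tert-butyldimethylsilyl)oxy]propanal | O=CCCO[Si](C)(C)C(C)(C)C | starting material
30 | methyl 5-[(tert-butyldimethylsilyl)oxy]-3-oxopentanoate | COC(=O)CC(=O)CCO[Si](C)(C)C(C)(C)C | intermediate
31 | 28 with the pivaloyloxymethyl group replaced by CH2–CH(CO2Me)–C(=O)–CH2CH2OTBS | C[C@H]1[C@H](C(=O)OC)C[C@H]2N(C[C@H]3CCC(=O)C=C(CC(C(=O)OC)C(=O)CCO[Si](C)(C)C(C)(C)C)[C@@]23C)C1=O | intermediate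
32 | enol triflate of 31 (triflate cis to the ring CH2) | C[C@H]1[C@H](C(=O)OC)C[C@H]2N(C[C@H]3CCC(=O)C=C(C/C(C(=O)OC)=C(\OS(=O)(=O)C(F)(F)F)CCO[Si](C)(C)C(C)(C)C)[C@@]23C)C1=O | intermediate
33 | ring-A cyclopentadiene lactam diester (rings A to D) | COC(=O)C1=C(CCO[Si](C)(C)C(C)(C)C)C2=C(C1)[C@]1(C)[C@H](CCC2=O)CN2C(=O)[C@@H](C)[C@H](C(=O)OC)C[C@H]12 | intermediate
34 | pentacyclic hydroxyfulvene lactam (O-silyl, lactam C=O next to N) | COC(=O)C1=C(CCO[Si](C)(C)C(C)(C)C)C2=C3C1=C(O)[C@@H]1C[C@H]4N(C[C@@H](CCC2=O)[C@@]34C)C(=O)[C@H]1C | intermediate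
35 | N,O-silyl hemiaminal of 34 (fulvenol drawn free) | COC(=O)C1=C(CCO[Si](C)(C)C(C)(C)C)C2=C3C1=C(O)[C@@H]1C[C@H]4N(C[C@@H](CCC2=O)[C@@]34C)C(O[Si](C)(C)O[SiH](C)C)[C@H]1C | intermediate
36 | O-(tert-butyldimethylsilyl) derivative of the target | COC(=O)C1=C(CCO[Si](C)(C)C(C)(C)C)C2=C3C1=C(O)[C@@H]1C[C@H]4N(C[C@@H](CCC2=O)[C@@]34C)C[C@H]1C | intermediate
37 | target | COC(=O)C1=C(CCO)C2=C3C1=C(O)[C@@H]1C[C@H]4N(C[C@@H](CCC2=O)[C@@]34C)C[C@H]1C | target

**Totals**
Total step count: 25. Longest linear sequence: 23 steps (steps 1–12, 14–18 and 20–25, from cycloheptanone); steps 13 and 19 prepare the two side fragments.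

**Three steps most likely to fail**

Step 16. The azide may be consumed by Lewis-acid-promoted attack on the ring-B enone, or the oxyallyl cation may lose a proton before it is captured, so that ring expansion never starts. The fallback separates the two events and sets out from alcohol 12. Mesylation (MsCl, Et3N) should give mesylate F1. Ozonolysis as in step 11 gives aldehyde F2, methylenation as in step 12 gives enal F3, alkenylzinc addition as in step 14 gives carbinol F4, and oxidation as in step 15 gives the azide-free dienone F5. A reductive Nazarov cyclization (BF3·OEt2, Et3SiH, CH2Cl2, −78 to 0 °C) should then give cyclopentanone F6. Displacement with NaN3 (DMF, 50 °C) gives azido ketone F7. An intramolecular Schmidt reaction of the alkyl azide with the cyclopentanone (TiCl4, CH2Cl2, 0 °C to rt; the carbon bearing the tether migrates) expands the five-membered ketone to the fused six-membered lactam and comes back to the route at 25.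

Step 23. The doubly acyl-stabilised cyclopentadienide may attack the methyl ester too slowly, so that the diene dimerises or decomposes on heating. The fallback sets out from 33. Hydrolysis with LiOH (1.1 equiv, THF/H2O, 0 °C) should cleave only the aliphatic ester, the ring ester being deactivated in the cyclopentadienide, and give acid F8. 1-Chloro-N,N,2-trimethylprop-1-en-1-amine converts it into acid chloride F9, which is not isolated. Et3N with catalytic DMAP then brings about C-acylation of the cyclopentadienide by the acyl chloride, a known acylation of cyclopentadienides, and comes back to the route at 34.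

Step 22. Deprotonation of the hindered enone at its γ-position may be too slow under the coupling conditions, so that the alkenylpalladium species is lost by protonolysis, or the triflate geometry may not allow closure. The fallback sets out from β-keto ester 31 and leaves out the triflate. Acid-catalysed intramolecular aldol condensation (camphorsulfonic acid, benzene, 70 °C, water removal) between the dienol α-carbon of the cycloheptenone and the side-chain ketone, followed by dehydration, should give the cyclopentadiene directly and comes back to the route at 33; no compound outside the list is made (F0).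

**Further compounds**
F1 | step 16 | [(6S,7S)-7-allyl-7-methyl-6-{[(methylsulfonyl)oxy]methyl}-3-oxocyclohept-1-en-1-yl]methyl pivalate | CS(=O)(=O)OC[C@H]1CCC(=O)C=C(COC(=O)C(C)(C)C)[C@@]1(C)CC=C
F2 | step 16 | mesylate aldehyde (2-oxoethyl in place of allyl) | CS(=O)(=O)OC[C@H]1CCC(=O)C=C(COC(=O)C(C)(C)C)[C@@]1(C)CC=O
F3 | step 16 | mesylate enal (3-oxoprop-1-en-2-yl in place of allyl) | CS(=O)(=O)OC[C@H]1CCC(=O)C=C(COC(=O)C(C)(C)C)[C@@]1(C)C(=C)C=O
F4 | step 16 | mesylate divinyl carbinol (carbinol epimers) | CS(=O)(=O)OC[C@H]1CCC(=O)C=C(COC(=O)C(C)(C)C)[C@@]1(C)C(=C)C(O)/C(C)=C/CO[Si](C)(C)C(C)(C)C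
F5 | step 16 | mesylate dienone (azide-free analogue of 21) | CS(=O)(=O)OC[C@H]1CCC(=O)C=C(COC(=O)C(C)(C)C)[C@@]1(C)C(=C)C(=O)/C(C)=C/CO[Si](C)(C)C(C)(C)C
F6 | step 16 | mesylate cyclopentanone: 2-methyl-3-(silyloxymethyl)-5-substituted cyclopentanone on the quaternary carbon (ring epimers) | CS(=O)(=O)OC[C@H]1CCC(=O)C=C(COC(=O)C(C)(C)C)[C@@]1(C)C1CC(CO[Si](C)(C)C(C)(C)C)C(C)C1=O
F7 | step 16 | azido cyclopentanone (azidomethyl in place of the mesyloxymethyl group of F6) | [N-]=[N+]=NC[C@H]1CCC(=O)C=C(COC(=O)C(C)(C)C)[C@@]1(C)C1CC(CO[Si](C)(C)C(C)(C)C)C(C)C1=O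
F8 | step 23 | piperidinone carboxylic acid of 33 (ring-A methyl ester kept) | COC(=O)C1=C(CCO[Si](C)(C)C(C)(C)C)C2=C(C1)[C@]1(C)[C@H](CCC2=O)CN2C(=O)[C@@H](C)[C@H](C(=O)O)C[C@H]12
F9 | step 23 | acid chloride of F8 | COC(=O)C1=C(CCO[Si](C)(C)C(C)(C)C)C2=C(C1)[C@]1(C)[C@H](CCC2=O)CN2C(=O)[C@@H](C)[C@H](C(=O)Cl)C[C@H]12
F0 | step 22 | none | none
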